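**Plan**
Numbering follows the chromanone (O1, C2, C3, C4, C4a, C5–C8, C8a). Ring A is the carbocycle, ring B the pyranone, Cα/Cβ the CH and CH2 of the acid chain on C6, and ring C a temporary lactone.
Retrosynthetic cuts, in order: C8–prenyl; acid closed onto O5 (ring C); C8–CH2 of the lavandulyl group; Cβ–C(=O) and O5–C(=O) together; C6–Cα; O1–C2; C4–C4a.
Enabling feature: the path O5, C5, C6 (ring A), Cα, Cβ, carboxyl carbon is a six-membered ring. The acid is therefore a masked dihydrocoumarin. Its carbonyl carbon can enter as CO between the CH2 terminus of a C6 pent-1-en-2-yl group and the O5 phenol, and the hydrogen delivered to Cα creates that stereocentre.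
Forward order: ring A is bought as phloroglucinol, ring B closes by oxa-Michael addition, C6 is iodinated and alkenylated, and ring C closes by cyclocarbonylation. C8 then receives lavandulyl by Negishi coupling, ring C is opened, and ring A is dearomatised by prenylation at C8.
Stereochemistry: C2 (R) and C3 (S, cis) come from quinine catalysis with kinetic protonation, Cα (R) from a chiral bisphosphine on palladium, and C8 (R) from a chiral prenylpalladium complex. The lavandulyl centre comes from lipase-resolved (S)-lavandulol and is R in the target only through a change of CIP ranking.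
The cis C3 centre is epimerisable, so every step after step 3 avoids hot base and strong acid.

Key step: step 7

Assumption: the facial senses written for quinine and the (R,R)-bisphosphine follow the closest analogies. If either catalyst favours the other face, its enantiomer (quinidine for quinine) replaces it and nothing else changes. In step 7, the DTBM-SEGPHOS enantiomer that furnishes (R)-Cα is the one used.

**Step 1**
Reactants: 1 phloroglucinol; 2 tigloyl chloride
Product: 3 (E)-2-methyl-1-(2,4,6-trihydroxyphenyl)but-2-en-1-one
Conditions: AlCl3, CH2Cl2–PhNO2, 0 °C to rt; then cold 1 M HCl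
Reagents that add atoms: none
Why: Friedel–Crafts acylation of the threefold symmetric, very electron-rich ring can give only one monoketone, and keeping the aluminium-chelated product at or below room temperature should prevent the enone from closing to racemic chromanone.

**Step 2**
Reactants: 3 (E)-2-methyl-1-(2,4,6-trihydroxyphenyl)but-2-en-1-one
Product: 4 (E)-1-[2,6-dihydroxy-4-(methoxymethoxy)phenyl]-2-methylbut-2-en-1-one
Conditions: MOMCl (1.0 equiv), iPr2NEt, CH2Cl2, 0 °C
Reagents that add atoms: chloromethyl methyl ether, COCCl
Why: Selective O-alkylation (acetal formation) should occur at the para hydroxyl, the only one not held in a hydrogen bond to the ketone and the most acidic, while a short cold contact with a hindered amine is far too mild to trigger the ring closure reserved for step 3.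

**Step 3**
Reactants: 4 (E)-1-[2,6-dihydroxy-4-(methoxymethoxy)phenyl]-2-methylbut-2-en-1-one
Product: 5 (2R,3S)-5-hydroxy-7-(methoxymethoxy)-2,3-dimethylchroman-4-one (cis)
Conditions: (−)-quinine (20 mol %), PhCl, 15 °C
Reagents that add atoms: none
Why: Cinchona-alkaloid-catalysed asymmetric intramolecular oxa-Michael addition, known for o-tigloylphenols of the phloroglucinol series: the quinuclidine nitrogen activates one of the two equivalent ortho phenols and the C9 hydroxyl of quinine holds the ketone, so oxygen should add to one face of the enone (C2 = R), after which kinetic protonation of the enol on the face away from the new C2 methyl group places the C3 methyl cis to it (C3 = S).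

**Step 4**
Reactants: 5 (2R,3S)-5-hydroxy-7-(methoxymethoxy)-2,3-dimethylchroman-4-one
Product: 6 (2R,3S)-5-hydroxy-6-iodo-7-(methoxymethoxy)-2,3-dimethylchroman-4-one
Conditions: BnMe3N·ICl2 (1.0 equiv), CaCO3, CH2Cl2–MeOH, rt
Reagents that add atoms: benzyltrimethylammonium dichloroiodate, C[N+](C)(C)Cc1ccccc1.Cl[I-]Cl
Why: Electrophilic aromatic iodination with a dichloroiodate salt is known to go ortho to the free chelated 5-hydroxyl of 5-hydroxy-7-alkoxy chromones and flavones, which points to C6 and not C8, and CaCO3 takes up the HCl so that neither the acetal nor C3 is stressed.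

**Step 5**
Reactants: 7 2-bromopent-1-ene
Product: 9 4,4,5,5-tetramethyl-2-(pent-1-en-2-yl)-1,3,2-dioxaborolane, via pent-1-en-2-ylmagnesium bromide 8 (not isolated)
Conditions: Mg turnings, THF, rt; then iPrOBpin, −78 °C to rt; 1 M HCl
Reagents that add atoms: 2-isopropoxy-4,4,5,5-tetramethyl-1,3,2-dioxaborolane, CC(C)OB1OC(C)(C)C(C)(C)O1
Why: Grignard formation from the alkenyl bromide and trapping with a borate ester is the standard route to 1-substituted vinylboronates and fixes boron on the internal alkene carbon.

**Step 6**
Reactants: 6 (2R,3S)-5-hydroxy-6-iodo-7-(methoxymethoxy)-2,3-dimethylchroman-4-one; 9 4,4,5,5-tetramethyl-2-(pent-1-en-2-yl)-1,3,2-dioxaborolane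
Product: 10 (2R,3S)-5-hydroxy-7-(methoxymethoxy)-2,3-dimethyl-6-(pent-1-en-2-yl)chroman-4-one
Conditions: Pd(OAc)2, SPhos, K3PO4, THF–H2O, 40 °C
Reagents that add atoms: none
Why: Suzuki–Miyaura coupling with a bulky biarylphosphine tolerates an iodide flanked by two oxygens and a free phenol, and at this mild temperature ring A is present as its 5-phenolate, which lowers the acidity of the C3 hydrogen and should protect the cis relationship.

**Step 7**
Reactants: 10 (2R,3S)-5-hydroxy-7-(methoxymethoxy)-2,3-dimethyl-6-(pent-1-en-2-yl)chroman-4-one; 11 carbon monoxide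
Product: 12 (4R,8R,9S)-5-(methoxymethoxy)-8,9-dimethyl-4-propyl-3,4,8,9-tetrahydro-2H,10H-pyrano[2,3-f]chromene-2,10-dione (the chromanone with ring C: O5–C(=O)–CH2–(R)-CH(n-Pr)–C6)
Conditions: Pd(OAc)2 (5 mol %), DTBM-SEGPHOS (6 mol %, whichever enantiomer leads to (R)-Cα), CO (30 bar), H2 (5 bar), toluene, 80 °C, no added strong acid
Reagents that add atoms: carbon monoxide (compound 11), [C-]#[O+]
Why: A palladium hydride generated from Pd(OAc)2, the bisphosphine and H2 adds across the C6 pent-1-en-2-yl group with hydrogen going to Cα and palladium to the terminal carbon, CO inserts into the primary alkyl–palladium bond, and the O5 phenol attacks the acylpalladium, which forms Cβ–C(=O) and O5–C(=O) and returns the hydride. The closest known reaction type is the palladium-catalysed cyclocarbonylation (intramolecular hydroesterification) of 2-alkenylphenols to 3,4-dihydrocoumarins, for which asymmetric versions with chiral phosphines exist. Ring C (O5–C5–C6–Cα–Cβ–C=O) closes by 6-exo-trig attack of O5 on the acyl carbon. Cα (R) is set in the hydropalladation, where the chiral pocket of the bisphosphine chooses the alkene face, C2 and C3 being too remote to matter. The step needs palladium at the terminal carbon, secured because the alternative is a tertiary alkylpalladium wedged between O5 and O7, and it needs capture by O5 only, secured by the acetal on O7. Leaving out strong acid keeps the methoxymethyl ether, prevents Markovnikov addition of O5–H to the alkene (dihydrobenzofuran) and spares C3, while the two ortho oxygens twist the alkene out of the plane of ring A and so slow its isomerisation to the internal styrene.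

**Step 8**
Reactants: 12 tricyclic lactone
Product: 13 (4R,8R,9S)-6-iodo-5-(methoxymethoxy)-8,9-dimethyl-4-propyl-3,4,8,9-tetrahydro-2H,10H-pyrano[2,3-f]chromene-2,10-dione (iodine on C8 of the chromanone numbering)
Conditions: NIS, TFA (10 mol %), MeCN, 0 °C to rt
Reagents that add atoms: N-iodosuccinimide, O=C1CCC(=O)N1I
Why: Electrophilic aromatic iodination: C8 is the only ring A carbon that still bears hydrogen and it sits between two ether oxygens, so N-iodosuccinimide with a trace of acid should suffice without harm to acetal, lactone or C3.

**Step 9**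
Reactants: 14 (±)-lavandulol
Product: 15 (S)-lavandulol, (2S)-5-methyl-2-(prop-1-en-2-yl)hex-4-en-1-ol
Conditions: immobilised Candida antarctica lipase B, vinyl acetate, MTBE, rt, taken beyond half conversion; chromatography
Reagents that add atoms: none
Why: Lipase-catalysed kinetic resolution by irreversible transesterification: the enzyme acylates (R)-lavandulol faster, so the S alcohol stays behind and should become highly enriched once conversion is taken beyond one half.

**Step 10**
Reactants: 15 (S)-lavandulol
Product: 16 (S)-lavandulyl iodide, (5S)-5-(iodomethyl)-2,6-dimethylhepta-2,6-diene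
Conditions: I2, PPh3, imidazole, CH2Cl2, 0 °C
Reagents that add atoms: iodine, [I][I]
Why: Appel-type iodination is an SN2 displacement at the primary carbon beside the stereocentre, which is therefore untouched.

**Step 11**
Reactants: 13 iodo lactone; 16 (S)-lavandulyl iodide
Product: 18 (4R,8R,9S)-5-(methoxymethoxy)-8,9-dimethyl-6-[(2R)-5-methyl-2-(prop-1-en-2-yl)hex-4-en-1-yl]-4-propyl-3,4,8,9-tetrahydro-2H,10H-pyrano[2,3-f]chromene-2,10-dione, via (S)-lavandulylzinc iodide 17 (not isolated)
Conditions: 16, Zn dust, LiCl, THF, 25 °C; then 13, Pd(OAc)2, SPhos, THF, 25 to 45 °C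
Reagents that add atoms: none
Why: Negishi sp3–sp2 coupling joins C8 to the lavandulyl CH2 under base-free conditions that spare lactone, ketone and C3, and it is preferred because a β-branched non-allylic halide is too poor an electrophile for C-alkylation of a phenolate; the stereocentre is a spectator (its descriptor becomes R only through the changed CIP ranking) provided the bulky ligand makes reductive elimination outrun β-hydride elimination.

**Step 12**
Reactants: 18 lavandulyl lactone methoxymethyl ether
Product: 19 (4R,8R,9S)-5-hydroxy-8,9-dimethyl-6-[(2R)-5-methyl-2-(prop-1-en-2-yl)hex-4-en-1-yl]-4-propyl-3,4,8,9-tetrahydro-2H,10H-pyrano[2,3-f]chromene-2,10-dione (free O7–H)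
Conditions: ZnBr2, n-PrSH, CH2Cl2, 0 °C, minutes
Reagents that add atoms: none
Why: Lewis-acid-assisted thiolysis of the formaldehyde acetal is complete within minutes without protic acid, so O7–H should be released without adding to the neighbouring isopropenyl group, without opening ring C and without enolising C4.

**Step 13**
Reactants: 19 hydroxy lactone
Product: 20 (R)-3-{(2R,3S)-5,7-dihydroxy-2,3-dimethyl-8-[(2R)-5-methyl-2-(prop-1-en-2-yl)hex-4-en-1-yl]-4-oxochroman-6-yl}hexanoic acid (used at once)
Conditions: LiOH, THF–H2O, 0 °C; then 1 M HCl to pH 4, 0 °C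
Reagents that add atoms: lithium hydroxide, [Li+].[OH-]
Why: Saponification of an aryl ester is fast even in the cold, the phenolate character of ring A under these conditions damps the acidity of the C3 hydrogen, and cold acidification with immediate use should forestall re-lactonisation.

**Step 14**
Reactants: 21 prenol (3-methylbut-2-en-1-ol)
Product: 22 methyl 3-methylbut-2-en-1-yl carbonate
Conditions: ClCO2Me, pyridine, CH2Cl2, 0 °C
Reagents that add atoms: methyl chloroformate, COC(=O)Cl
Why: Acylation of a primary allylic alcohol with a chloroformate is routine and gives the leaving group needed for base-free ionisation in step 15.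

**Step 15**
Reactants: 20 dihydroxy acid; 22 methyl 3-methylbut-2-en-1-yl carbonate
Product: 23 target, (R)-3-{(2R,3S,8R)-5-hydroxy-2,3-dimethyl-8-(3-methylbut-2-en-1-yl)-8-[(2R)-5-methyl-2-(prop-1-en-2-yl)hex-4-en-1-yl]-4,7-dioxo-3,4,7,8-tetrahydro-2H-chromen-6-yl}hexanoic acid
Conditions: Pd2(dba)3·CHCl3 (2.5 mol %), (1R,2R)-N,N'-bis[2-(diphenylphosphanyl)benzoyl]cyclohexane-1,2-diamine (7.5 mol %), 22 (1.05 equiv), degassed CH2Cl2, 0 °C to rt, no added base
Reagents that add atoms: none
Why: Proposed new method: zerovalent palladium should ionise 22 with loss of CO2 to a cationic 1,1-dimethylallylpalladium complex and methoxide, the only base present; the deprotonated 5,7-dihydroxychromanone is an ambident phloroglucinolate whose O-prenylation (at O7 or at the carboxylate) is reversible under the catalyst whereas C–C bond formation is not, so material should funnel to carbon, to C8 rather than C6 because C6 carries the α-branched chain, and to the CH2 terminus of the allyl unit because two fully substituted carbons cannot be joined; the chiral pocket of the bisphosphine selects the face of C8 (R), and tautomerisation to the C5 enol and C7 ketone gives 23; the closest known reactions are the palladium-catalysed asymmetric allylic dearomatisation of naphthols and phenols, the palladium-catalysed enantioselective dearomative prenylation of indoles, and the racemic Tsuji–Trost-type and base-mediated alkylative dearomatisations of acylphloroglucinols.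

**Compound list**
1 | phloroglucinol (benzene-1,3,5-triol) | Oc1cc(O)cc(O)c1 | starting material
2 | tigloyl chloride, (E)-2-methylbut-2-enoyl chloride | C/C=C(\C)C(=O)Cl | starting material
3 | (E)-2-methyl-1-(2,4,6-trihydroxyphenyl)but-2-en-1-one | C/C=C(\C)C(=O)c1c(O)cc(O)cc1O | intermediate
4 | (E)-1-[2,6-dihydroxy-4-(methoxymethoxy)phenyl]-2-methylbut-2-en-1-one | C/C=C(\C)C(=O)c1c(O)cc(OCOC)cc1O | intermediate
5 | (2R,3S)-5-hydroxy-7-(methoxymethoxy)-2,3-dimethylchroman-4-one | COCOc1cc2O[C@H](C)[C@H](C)C(=O)c2c(O)c1 | intermediate
6 | (2R,3S)-5-hydroxy-6-iodo-7-(methoxymethoxy)-2,3-dimethylchroman-4-one | COCOc1cc2O[C@H](C)[C@H](C)C(=O)c2c(O)c1I | intermediate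
7 | 2-bromopent-1-ene | C=C(Br)CCC | starting material
8 | pent-1-en-2-ylmagnesium bromide | C=C(CCC)[Mg]Br | intermediate
9 | 4,4,5,5-tetramethyl-2-(pent-1-en-2-yl)-1,3,2-dioxaborolane | C=C(CCC)B1OC(C)(C)C(C)(C)O1 | intermediate
10 | (2R,3S)-5-hydroxy-7-(methoxymethoxy)-2,3-dimethyl-6-(pent-1-en-2-yl)chroman-4-one | COCOc1cc2O[C@H](C)[C@H](C)C(=O)c2c(O)c1C(=C)CCC | intermediate
11 | carbon monoxide | [C-]#[O+] | starting material
12 | (4R,8R,9S)-5-(methoxymethoxy)-8,9-dimethyl-4-propyl-3,4,8,9-tetrahydro-2H,10H-pyrano[2,3-f]chromene-2,10-dione | COCOc1cc2O[C@H](C)[C@H](C)C(=O)c2c3OC(=O)C[C@@H](CCC)c13 | intermediate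
13 | (4R,8R,9S)-6-iodo-5-(methoxymethoxy)-8,9-dimethyl-4-propyl-3,4,8,9-tetrahydro-2H,10H-pyrano[2,3-f]chromene-2,10-dione | COCOc1c(I)c2O[C@H](C)[C@H](C)C(=O)c2c3OC(=O)C[C@@H](CCC)c13 | intermediate
14 | (±)-lavandulol, 5-methyl-2-(prop-1-en-2-yl)hex-4-en-1-ol | C=C(C)C(CC=C(C)C)CO | starting material
15 | (S)-lavandulol | C=C(C)[C@H](CC=C(C)C)CO | intermediate
16 | (S)-lavandulyl iodide | C=C(C)[C@H](CC=C(C)C)CI | intermediate
17 | (S)-lavandulylzinc iodide | C=C(C)[C@H](CC=C(C)C)C[Zn]I | intermediate
18 | (4R,8R,9S)-5-(methoxymethoxy)-8,9-dimethyl-6-[(2R)-5-methyl-2-(prop-1-en-2-yl)hex-4-en-1-yl]-4-propyl-3,4,8,9-tetrahydro-2H,10H-pyrano[2,3-f]chromene-2,10-dione | COCOc1c(C[C@@H](CC=C(C)C)C(C)=C)c2O[C@H](C)[C@H](C)C(=O)c2c3OC(=O)C[C@@H](CCC)c13 | intermediate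
19 | (4R,8R,9S)-5-hydroxy-8,9-dimethyl-6-[(2R)-5-methyl-2-(prop-1-en-2-yl)hex-4-en-1-yl]-4-propyl-3,4,8,9-tetrahydro-2H,10H-pyrano[2,3-f]chromene-2,10-dione | Oc1c(C[C@@H](CC=C(C)C)C(C)=C)c2O[C@H](C)[C@H](C)C(=O)c2c3OC(=O)C[C@@H](CCC)c13 | intermediate
20 | (R)-3-{(2R,3S)-5,7-dihydroxy-2,3-dimethyl-8-[(2R)-5-methyl-2-(prop-1-en-2-yl)hex-4-en-1-yl]-4-oxochroman-6-yl}hexanoic acid | Oc1c(C[C@@H](CC=C(C)C)C(C)=C)c2O[C@H](C)[C@H](C)C(=O)c2c(O)c1[C@H](CCC)CC(=O)O | intermediate
21 | prenol, 3-methylbut-2-en-1-ol | CC(C)=CCO | starting material
22 | methyl 3-methylbut-2-en-1-yl carbonate | COC(=O)OCC=C(C)C | intermediate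
23 | CNP0266113.2, (2R,3S,8R)-configured dearomatised chromanone acid with (R)-Cα and (2R)-lavandulyl group | C=C(C)[C@H](CC=C(C)C)C[C@@]1(CC=C(C)C)C(=O)C([C@H](CCC)CC(=O)O)=C(O)C2=C1O[C@H](C)[C@H](C)C2=O | target

**Step count**
Total step count: 15.
Longest linear sequence: 11 steps from phloroglucinol (steps 1, 2, 3, 4, 6, 7, 8, 11, 12, 13, 15).

**Steps most likely to fail**

1. Step 15 (labelled step).
- What may go wrong: the prenyl group may stay parked on O7 or on the carboxylate instead of being passed on to carbon. Attack may drift to C6. The ligand may distinguish the two faces of C8 poorly against the bias of the chiral substrate.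
- Fallback (known, uncatalysed chemistry), setting out from 20: base-mediated alkylative dearomatisation as practised for hop β-acids and other acylphloroglucinols. Compound 20 is dissolved in cold aqueous KOH, prenyl bromide is added at 0 °C and the mixture is acidified in the cold. This should deliver 23 together with the C8 epimer of the target F1. The two are diastereomers and are parted by reversed-phase chromatography, and the route is rejoined at 23.

2. Step 7.
- What may go wrong: hydropalladation of the twisted, doubly flanked alkene may be slow. This would leave room for isomerisation to the internal alkene, for hydrogenation, or for weak discrimination of the alkene faces.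
- Fallback, setting out from 10: ring construction and stereocontrol are separated while the same two bonds to the carbonyl carbon are still made from 10 and CO. Oxidative cyclocarbonylation of the 2-alkenylphenol (Pd(OAc)2, 1,4-benzoquinone, CO, MeCN, heat) should give the 4-propylcoumarin F2. A copper hydride asymmetric conjugate reduction of the coumarin then sets Cα (Cu(OAc)2·H2O, (S)-DTBM-SEGPHOS or its antipode as required, (EtO)2MeSiH, t-BuOH, toluene, rt). The trioxygenated, α-branched C4 ketone is the less reactive acceptor. The route is rejoined at 12.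

3. Step 11.
- What may go wrong: oxidative addition and transmetalation at an iodide wedged between two oxygens may be sluggish. β-Hydride elimination from the lavandulylpalladium intermediate may then reduce the iodide and erode the side-chain stereocentre through re-insertion.
- Fallback, setting out from 12 and 16: the order of the two C8 alkylations is reversed and no cross-coupling is used. Thiolysis of the acetal of 12 (ZnBr2, n-PrSH) should give the 7-hydroxy lactone F3. Cold aqueous KOH opens ring C, and prenyl bromide alkylates the only free ring position to give the 8-prenyl dihydroxy acid F4. Alkylative dearomatisation of F4 with iodide 16 (LiHMDS, THF, 0 °C to rt) is a transformation known for prenylated acylphloroglucinols and lavandulyl iodide. It should give 23 beside the C8 epimer of the target F1, to be separated by chromatography, and the route is rejoined at 23.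

**Further compounds**
F1 | step 15 | C8 epimer of the target, (2R,3S,8S) with (R)-Cα and (2R)-lavandulyl group | C=C(C)[C@H](CC=C(C)C)C[C@]1(CC=C(C)C)C(=O)C([C@H](CCC)CC(=O)O)=C(O)C2=C1O[C@H](C)[C@H](C)C2=O
F2 | step 7 | (8R,9S)-5-(methoxymethoxy)-8,9-dimethyl-4-propyl-8,9-dihydro-2H,10H-pyrano[2,3-f]chromene-2,10-dione | COCOc1cc2O[C@H](C)[C@H](C)C(=O)c2c3OC(=O)C=C(CCC)c13
F3 | step 11 | (4R,8R,9S)-5-hydroxy-8,9-dimethyl-4-propyl-3,4,8,9-tetrahydro-2H,10H-pyrano[2,3-f]chromene-2,10-dione | Oc1cc2O[C@H](C)[C@H](C)C(=O)c2c3OC(=O)C[C@@H](CCC)c13
F4 | step 11 | (R)-3-[(2R,3S)-5,7-dihydroxy-2,3-dimethyl-8-(3-methylbut-2-en-1-yl)-4-oxochroman-6-yl]hexanoic acid | Oc1c(CC=C(C)C)c2O[C@H](C)[C@H](C)C(=O)c2c(O)c1[C@H](CCC)CC(=O)O
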